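E cannot fall by more than the D you charged, if the two react one to one. The runs point that way: at their last readings maple had lost 0.187 M of E and elm 0.188 M, against 0.198 M of D in each.

the same everywhere: D 0.198 M
- cedar: E 0.15 M; run made earlier
- maple: E 0.29 M; run made earlier
- elm: E 0.30 M; run made earlier
- epsilon: E 0.18 M; time 1.0 h
- eta: E 0.40 M; time 0.25 h

| run | time / min | Q / % | E / % |
|---|---|---|---|
| cedar | 5.00 | 11.7 | 68.9 |
| cedar | 10.0 | 22.4 | 54.3 |
| cedar | 15.0 | 29.0 | 41.0 |
| cedar | 30.0 | 39.4 | 25.5 |
| cedar | 60.0 | 42.2 | 8.6 |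
| maple | 5.00 | 11.3 | 75.8 |
| maple | 10.0 | 18.2 | 60.5 |
| maple | 15.0 | 23.7 | 53.0 |
| maple | 30.0 | 30.5 | 41.2 |
| maple | 60.0 | 29.2 | 35.6 |
| elm | 5.00 | 11.8 | 72.5 |
| elm | 10.0 | 18.9 | 61.2 |
| elm | 15.0 | 24.2 | 51.2 |
| elm | 30.0 | 27.3 | 42.2 |
| elm | 60.0 | 31.3 | 37.2 |

(scatter of a reading: 1 percentage point)

- which one finishes higher in amount of Q, in percent of the E charged ("neither" within 2 percentage points) (epsilon / eta / neither)
- amount of Q at the end, in percent of the E charged, epsilon
- amount of Q at the end, in percent of the E charged, eta



So fold the charges into one number, r, the moles of D charged per mole of E. When r is below one, D is the limiting reagent. Let s be the Q formed per E lost; the last readings of maple and elm give s = 0.476. Define the capped yield Y as s times the smaller of one and r. For eta, r = 0.495, so Y = 23.5%. For epsilon, r = 1.10, so Y = 47.6%.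

But r holds no time, so test it. Elm at 15.0 min, eta's time, held 77.3% of the Q of its last reading. That puts eta near 18.2%, and I expect somewhat more, since eta has the larger excess of E. Cedar at 60.0 min, epsilon's time, read 42.2%. Epsilon has less D per E than cedar, so I expect it a little lower. My call is epsilon.

The forecast also says epsilon, with 41.5% for epsilon and 20% for eta. Its ground: “So E + D gives Q in parallel with a side product, taking about half of the E.”

The simulation gives epsilon: epsilon 39.8%, eta 20.9%.

    J ⇌ G (K = 2.90, k = 0.00750 min⁻¹)
    J ⇌ Q (K = 1.24, k = 0.376 min⁻¹)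
    D + Q → Z (k = 0.0142 L mol⁻¹ min⁻¹)
    E + D → J + X (k = 0.401 L mol⁻¹ min⁻¹)

The gap of 19 percentage points is far wider than the margin of 2 points. Eta ends below its Y of 23.5%, with D still at 17% of its charge. Now take the neighbouring flask, which is eta with 1.0 M of E. There r is 0.198 equiv, and Y comes to 9.42%. In that neighbouring flask, D is down to 0.634% of its charge at 0.250 h, E has lost 19.6% of its charge, and Q, slightly above that Y, stands at 10.4%.

(The data stem from a simulated flask from invented constants, noise included.)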